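in all of them: second end groups 1.00 equiv

|  | first end groups | third end groups | time | remark |
|---|---|---|---|---|
| green | 0.50 M | 1.00 equiv | 2.0 d | everything together in a closed stirred flask, run for 2.0 d |
| ochre | 0.50 M | 1.00 equiv (fed, over 2.00 d) | 2.0 d | all but third end groups at the start; third end groups goes in evenly over 2.00 d, the run ends at 2.0 d |
| violet | 0.50 M | 1.00 equiv |  | one stirred flow tank at steady state, fed with the mixture as stated, mean residence time 2.0 d |
| grey | 0.50 M (fed, over 2.00 d) | 1.00 equiv | 2.0 d | all but first end groups at the start; first end groups goes in evenly over 2.00 d, the run ends at 2.0 d |

    first end groups + second end groups → links (k1 = 3.26 × 10⁻⁵ /M/s)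
    second end groups + third end groups → links of the second sort (k2 = 2.89 × 10⁻⁵ /M/s)
    second end groups → decomposed reagent (k3 = 3.87 × 10⁻⁵ /s)

- the stated concentrations are those of everything mixed, before any reaction; amounts are the same in each set-up
- the feed brings no volume worth counting
- run time (green): 2.0 d

- order of the set-ups by the amount of links at the outlet or at the end, in percent of the first end groups put in, highest first (green / ochre / violet / grey)
- amount of links at the outlet or at the end, in percent of the first end groups put in, green
- amount of links at the outlet or at the end, in percent of the first end groups put in, ochre
- amount of links at the outlet or at the end, in percent of the first end groups put in, violet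
- amount of links at the outlet or at the end, in percent of the first end groups put in, grey

1. Follow one second end group from the start and compare its fates at that moment. Decomposition halves second end groups in t_d = 0.207 d. First end groups at their charge, acting alone, halve them in t_L = 0.492 d. The run of 2.0 d is longer than either, so the yield is a competition and not a matter of the clock.

2. The link ratio is ρ = t_d/t_L = 0.421, links formed per second end group decomposed; it is a selectivity factor. Without third end groups, the share going to links is s = ρ/(1+ρ), at the start 29.6%.

3. Ochre: third end groups enter over 2.00 d, longer than t_d, so after one t_d just 10.3% of them are in, and they are left out here. If first end groups fall by that share as links form, ρ comes down to 0.296 and s to 22.9%. The mean of the two shares is an estimate of 26.2% links in ochre.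

4. Green: third end groups are present from the start, and the starting share drops to 23.5%. Grey: after one t_d, 10.3% of the first end groups are in, so ρ is 0.0436. Violet is not reckoned here. Ochre starts at a higher share than green, and ρ in grey after one t_d stands below the lowered ρ of ochre; the reckoned order is ochre, green, grey.

5. The forecast gives ochre > green > violet > grey, with green 21.8%, ochre 25.9%, violet 19% and grey 3.2%. For ochre it stands slightly below the estimate here. Its ground: “The second end groups are lost quickly, mostly to their own decomposition”.

6. The flasks give ochre > green > violet > grey: green 21.8%, ochre 26.0%, violet 19.0%, grey 3.07%. In ochre, 74.0% of the first end groups stand at the end, so ρ there has come down to 0.312. ρ contains no amount of second end groups, so a proportional reckoning from grey puts a neighbour like grey with 4.00 equiv of second end groups at 12.3%; that neighbour ends at 12.1% links.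

Its constants are made up; the flask was simulated.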